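## Retrosynthetic overview
1. The target is the formal water adduct of (+)-agathic acid across C13=C14. The one strategic disconnection is the C13–O bond, and C13 is the only stereocentre that has to be made.
2. C13–OH/C14–H comes from reductive C14–O scission of a (13R,14S)-glycidic ester. That ester comes from catalyst-controlled nucleophilic oxygen transfer to the (E)-enoate (C13–O bond first, then oxirane closure).
3. Both carboxyl groups travel as allyl esters, put on in one operation and taken off in one operation under neutral conditions.
4. Ring order: rings A and B (C4, C5, C9, C10 and the 8(17)-methylene) are bought intact. The only ring formed is the oxirane (step 2), and it is opened again in step 3.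

Assumption: (+)-agathic acid, the main monomeric acid of Manila copal (a commodity resin), is sold by natural-product suppliers. It is taken here as a cheap commercial chiral-pool material with the (4S,5R,9S,10R,13E) configuration.

## Route

Step 1
Reactants: 1 (+)-agathic acid; 2 allyl bromide
Product: 3 diallyl agathate
Conditions: K2CO3 (3 equiv), 2 (2.6 equiv), DMF, rt, 14 h
Reagents that add atoms: allyl bromide, C=CCBr
Why: Carboxylate O-alkylation (SN2 at the allyl carbon) never touches the acyl carbon, so the hindered axial C19 acid is esterified as easily as the C15 acid, and neither the stereocentres nor the E-alkene are affected.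

Step 2
Reactants: 3 diallyl agathate; 4 tert-butyl hydroperoxide
Product: 6 diallyl (13R,14S)-13,14-epoxylabd-8(17)-ene-15,19-dioate, via C13 tert-butylperoxy enolate 5 (not isolated)
Conditions: Y(OiPr)3/(R)-BINOL/Ph3As=O (1:1:1, 20 mol%), 4 (5.5 M in decane, 2 equiv), 4 Å MS, THF, rt, 48–72 h
Reagents that add atoms: tert-butyl hydroperoxide, CC(C)(C)OO
Why: Proposed new method: catalyst-controlled Weitz–Scheffer epoxidation of a β,β-dialkyl enoate, a substrate class on which this chemistry has not been shown; the trivalent yttrium BINOLate binds the C15 ester carbonyl as a Lewis acid and carries tBuOO− as its own ligand, so the α-effect nucleophile is delivered inside the chiral pocket to the Re face of C13 (C13–O bond, 13R), and enolate 5 then displaces tBuO− from the O–O bond, an irreversible closure that removes the unfavourable equilibrium of ordinary oxa-Michael additions to β,β-disubstituted enoates; a nucleophilic oxidant ignores the 8(17)-methylene and the allyl groups, the remote decalin centres exert no bias so the ligand decides, (R)-BINOL is chosen because this catalyst family is expected to turn (E)-acceptors into (αS,βR)-epoxides, which maps onto (14S,13R), and any leakage at C14 is harmless because C14 becomes achiral in step 3; closest known reaction type: rare-earth alkoxide/BINOL/Ph3As=O/TBHP epoxidation of (E)-β-monosubstituted α,β-unsaturated esters, amides and ketones.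

Step 3
Reactants: 6 diallyl (13R,14S)-13,14-epoxylabd-8(17)-ene-15,19-dioate
Product: 7 diallyl (13R)-13-hydroxylabd-8(17)-ene-15,19-dioate
Conditions: SmI2 (2.5 equiv, 0.1 M in THF), HMPA (5 equiv), Me2NCH2CH2OH (2.5 equiv), THF, 0 °C, 10 min; aq. NaHCO3
Reagents that add atoms: none
Why: SmI2 reductive opening of an α,β-epoxy ester: two single-electron transfers from divalent samarium break only the C14–O bond next to the ester, the amino alcohol protonates C14 at once, and the C13–O bond keeps its configuration.

Step 4
Reactants: 7 diallyl (13R)-13-hydroxylabd-8(17)-ene-15,19-dioate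
Product: 8 (13R)-13-hydroxylabd-8(17)-ene-15,19-dioic acid (target)
Conditions: Pd(PPh3)4 (5 mol%), morpholine (6 equiv), THF, rt, 2 h; then 1 M KHSO4
Reagents that add atoms: none
Why: Tsuji–Trost-type deallylation: zerovalent palladium ionises both esters at the allyl carbon, far from the hindered C19 acyl centre, morpholine traps the π-allyl units, and the neutral conditions spare the tertiary β-hydroxy acid, the 8(17)-methylene and every stereocentre.

## Compound list
1 | (+)-agathic acid, (4S,5R,9S,10R,13E)-labda-8(17),13-diene-15,19-dioic acid | C=C1CC[C@@H]2[C@](C)(CCC[C@]2(C)C(=O)O)[C@H]1CC/C(C)=C/C(=O)O | starting material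
2 | allyl bromide | C=CCBr | starting material
3 | diallyl agathate, diallyl (4S,5R,9S,10R,13E)-labda-8(17),13-diene-15,19-dioate | C=C1CC[C@@H]2[C@](C)(CCC[C@]2(C)C(=O)OCC=C)[C@H]1CC/C(C)=C/C(=O)OCC=C | intermediate
4 | tert-butyl hydroperoxide | CC(C)(C)OO | starting material
5 | C13 tert-butylperoxy enolate (13R; yttrium-bound; drawn as the free anion) | C=C1CC[C@@H]2[C@](C)(CCC[C@]2(C)C(=O)OCC=C)[C@H]1CC[C@@](C)(OOC(C)(C)C)C=C([O-])OCC=C | intermediate
6 | diallyl (13R,14S)-13,14-epoxylabd-8(17)-ene-15,19-dioate | C=C1CC[C@@H]2[C@](C)(CCC[C@]2(C)C(=O)OCC=C)[C@H]1CC[C@@]3(C)O[C@@H]3C(=O)OCC=C | intermediate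
7 | diallyl (13R)-13-hydroxylabd-8(17)-ene-15,19-dioate | C=C1CC[C@@H]2[C@](C)(CCC[C@]2(C)C(=O)OCC=C)[C@H]1CC[C@@](C)(O)CC(=O)OCC=C | intermediate
8 | (4S,5R,9S,10R,13R)-13-hydroxylabd-8(17)-ene-15,19-dioic acid | C=C1CC[C@@H]2[C@](C)(CCC[C@]2(C)C(=O)O)[C@H]1CC[C@@](C)(O)CC(=O)O | target

## Step count and risks
Total step count: 4. Longest linear sequence: 4 (1 → 3 → 6 → 7 → 8).

**Step 2 (the proposed new step).**
- Risk: a β,β-dialkyl enoate is a much weaker acceptor than the β-monosubstituted esters this catalyst family is known for, so conversion may stall. Reversible peroxide addition could also leak E to Z and erode the ratio at C13.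
- Fallback: all known chemistry. It sets out from 3 and comes back at 7, so step 3 is bypassed as well.
- iBu2AlH (2.1 equiv, CH2Cl2, −78 °C) reduces only the unhindered conjugated C15 ester, giving allyl isocupressate F1.
- Sharpless asymmetric epoxidation (Ti(OiPr)4, D-(−)-diisopropyl tartrate, 4, 4 Å MS, CH2Cl2, −20 °C) forms the C13–O bond under hydroxyl direction and gives the (13R,14R)-epoxy alcohol F2. The sense follows geraniol, which gives the (2R,3R)-epoxide with the D-tartrate.
- Dess–Martin periodinane/NaHCO3 gives the (13R,14S)-epoxy aldehyde F3.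
- A thiazolium carbene (3-benzyl-4,5-dimethylthiazolium chloride, iPr2NEt, allyl alcohol, CH2Cl2, 30 °C) then runs the internal redox esterification. The C14–O bond is expelled and the aldehyde carbon ends as the allyl ester, giving 7.

**Step 3.**
- Risk: loss of the samarium alkoxide from the enolate would return enoate 3. Retro-aldol cleavage of the tertiary alkoxide is possible, as is 5-exo closure of the C14 radical onto its own allyl ester.
- Fallback: it sets out from 6 and comes back at 7, using a two-electron polar route in place of electron transfer (PhSeSePh/NaBH4 in EtOH with AcOH, rt).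
- The selenolate opens the oxirane by SN2 at C14, with inversion, giving the α-phenylselanyl β-hydroxy ester F4.
- A second selenolate attacks selenium, and the resulting ester enolate is protonated by the solvent to give 7. The C13–O bond is never broken.

**Step 4.**
- Risk: a palladium hydride side path could move the 8(17)-alkene into the ring, and the C19 ester could be released incompletely.
- Fallback: it sets out from 7 and comes back at 8. It is metal-free and uses two different cleavage modes.
- LiOH (THF/H2O, 0 °C to rt) hydrolyses only the unhindered C15 ester by acyl–oxygen cleavage, giving the 19-monoallyl ester F5. Its β-hydroxy carboxylate can no longer eliminate.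
- EtSNa (DMF, 60 °C) then removes the C19 allyl group by SN2 at the allyl carbon (alkyl–oxygen cleavage), which is unaffected by the hindrance at C4. Acidification gives 8.

## Further compounds
F1 | step 2 | allyl (13E)-15-hydroxylabda-8(17),13-dien-19-oate (allyl isocupressate) | C=C1CC[C@@H]2[C@](C)(CCC[C@]2(C)C(=O)OCC=C)[C@H]1CC/C(C)=C/CO
F2 | step 2 | allyl (13R,14R)-13,14-epoxy-15-hydroxylabd-8(17)-en-19-oate | C=C1CC[C@@H]2[C@](C)(CCC[C@]2(C)C(=O)OCC=C)[C@H]1CC[C@@]3(C)O[C@@H]3CO
F3 | step 2 | allyl (13R,14S)-13,14-epoxy-15-oxolabd-8(17)-en-19-oate | C=C1CC[C@@H]2[C@](C)(CCC[C@]2(C)C(=O)OCC=C)[C@H]1CC[C@@]3(C)O[C@@H]3C=O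
F4 | step 3 | diallyl (13R,14R)-13-hydroxy-14-(phenylselanyl)labd-8(17)-ene-15,19-dioate | C=C1CC[C@@H]2[C@](C)(CCC[C@]2(C)C(=O)OCC=C)[C@H]1CC[C@@](C)(O)[C@@H]([Se]c3ccccc3)C(=O)OCC=C
F5 | step 4 | (13R)-13-hydroxylabd-8(17)-ene-15,19-dioic acid 19-allyl ester | C=C1CC[C@@H]2[C@](C)(CCC[C@]2(C)C(=O)OCC=C)[C@H]1CC[C@@](C)(O)CC(=O)O
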